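12.9 mM min⁻¹ of J is what the alder run gains between 0.833 min and 2.50 min. This pace, the mM of J formed per minute on the straight stretch of a run, is read from the runs below and carries their scatter.

| setting | cedar | alder | flask |
|---|---|---|---|
| Q | 17 mM | 38 mM | 25 mM |
| G | 1.2 mM (held) | 1.2 mM (held) | 1.2 mM (held) |
| remark | run made earlier | run made earlier |  |
| time |  |  | 2.5 min |

| run | time / min | J / % | D / % |
|---|---|---|---|
| cedar | 0.333 | 8.1 | 64.2 |
| cedar | 0.833 | 46.6 | 30.0 |
| cedar | 1.50 | 82.4 | 9.9 |
| cedar | 2.50 | 97.9 | 1.1 |
| alder | 0.333 | 3.6 | 27.9 |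
| alder | 0.833 | 23.6 | 37.7 |
| alder | 1.50 | 48.3 | 22.8 |
| alder | 2.50 | 80.1 | 9.1 |

(each reading ± 0.5 percentage points)

- J present at 2.5 min, in percent of the Q charged
- D present at 2.5 min, in percent of the Q charged

- solid, in amounts per volume of the solution: Q
- the numbers in the tables scatter with a standard deviation of 0.5 percentage points
- at the start none of Q is in solution
- at the start none of G is in solution
- D means what is dissolved; the solid is not counted in it

The amounts in mM point to a zero-order stretch: at 0.833 min, cedar holds 7.92 mM of J and alder 8.97 mM, from charges of 17 mM and 38 mM. The bench rule is therefore a straight line, cJ = pace × (t − onset), with an onset from alder of 0.137 min.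

For the flask at 2.5 min, this line asks for 1.22 times the charge, so it has crossed its border. Cedar shows the bend, gaining 9.12 mM min⁻¹ between 0.833 min and 1.50 min, slower than the pace.

The remainder is then what is worth reckoning. The flask's extra charge costs 0.621 min at the pace, so my own reckoning sets the flask at 2.5 min on the cedar tail at 1.88 min. Log interpolation of cedar gives 1.34 mM not yet J, hence 94.7 % of J, and likewise 2.93 % of D.

The forecast gives 93.5 % of J and 3.5 % of D, by “Shifting one minute along the cedar curve”.

The flask gives 95.5 % of J and 3.20 % of D.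

    D ⇌ L (K = 2.00, k = 0.0429 s⁻¹)
    E → Z (k = 0.232 s⁻¹)
    L + Z → J (k = 15.9 M⁻¹ s⁻¹)
    Q ⇌ D, rate k4*(cs4 - [D]) while solid is left; crystals form when [D] > cs4 (solubility = 25.0 mM, k = 0.0445 s⁻¹)
    G ⇌ E, rate k5*(csat - [E]) (kL = 0.876 s⁻¹)

In the flask, the going into solution of Q had the midpoint of its turnover at 0.241 min, and Q stood at 0 % at 1.25 min. With cE at 0.949 mM at 1.25 min and a half-life of 3.0 s, E passed into Z at 13.2 mM min⁻¹, close to the pace 12.9 mM min⁻¹, while L fell from 22.7 % at 1.25 min to 1.31 % at 2.50 min and cZ rose from 2.18 mM to 8.94 mM. The straight line gives 57.4 % of J at 1.25 min, where the flask holds 56.5 %. For the same flask read at 40 s, the line gives 27.3 %, and that neighbour flask holds 24.9 %.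

(The runs stem from a simulated flask for an exercise.)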